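**Retrosynthetic overview**
- Target: (+)-acetoxycrenulide – furan-2(5H)-one ring A fused through its C3=C4 double bond to cyclooctene ring B, which carries a cis-fused cyclopropane ring C, an acetate, a methyl group and the (R)-6-methylhept-5-en-2-yl chain.
- Key disconnection: the ring A C3=C4 bond (shared with ring B), made by a transannular Horner–Wadsworth–Emmons reaction inside an 11-membered keto phosphono lactone. That lactone forms in the same flask from an acyclic bromoketone acid by carboxylate O-alkylation, so rings A and B appear together, last.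
- Enabling feature: the ring A ester unit C2(=O)–O1–C5H2 already links the olefinic carbons C3 and C4 in a 1,4-relationship, so the bond formation is a five-ring event. The cis-disubstituted ring C folds the six-carbon chain that becomes ring B, and the ketone at C4 sits on a cyclopropane carbon that cannot enolise.
- Seco-acid: the bond between the acetoxy carbon and the ring B CH2 is made by Fukuyama coupling of a Roche-ester-derived cyclopropyl alkylzinc (Charette cyclopropanation) with a citronellic-acid-derived thioester (Evans alkylation), followed by CBS reduction.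
- Ring order: C (step 5) → transient 11-membered lactone → A + B (step 23).

Key step: step 23

Remark: the phosphonate-bearing carbon of 23–31 (and F1–F3) forms as a mixture of both epimers and is left undefined in the SMILES; it becomes the sp2 carbon C3 of ring A in step 23, so the mixture converges.

**Fragment W (ring C, methyl stereocentre)**

Step 1
Reactants: 1 methyl (R)-3-hydroxy-2-methylpropanoate
Product: 2 methyl (R)-3-[(tert-butyldimethylsilyl)oxy]-2-methylpropanoate
Conditions: TBSCl, imidazole, DMF, 0 → 25 °C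
Reagents that add atoms: tert-butyldimethylsilyl chloride, CC(C)(C)[Si](C)(C)Cl
Why: Routine silylation of a primary alcohol; the purchased stereocentre becomes the methyl-bearing carbon of ring B.

Step 2
Reactants: 2 methyl (R)-3-[(tert-butyldimethylsilyl)oxy]-2-methylpropanoate
Product: 3 (R)-3-[(tert-butyldimethylsilyl)oxy]-2-methylpropanal
Conditions: iBu2AlH, CH2Cl2, −78 °C; MeOH quench at −78 °C, Rochelle salt
Reagents that add atoms: none
Why: Partial ester reduction through the cold-stable aluminium hemiacetal; cold quench and immediate use should prevent epimerisation of the alpha-methyl aldehyde.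

Step 3
Reactants: 3 (R)-3-[(tert-butyldimethylsilyl)oxy]-2-methylpropanal
Product: 4 methyl (2Z,4S)-5-[(tert-butyldimethylsilyl)oxy]-4-methylpent-2-enoate
Conditions: (CF3CH2O)2P(O)CH2CO2Me, KN(SiMe3)2, 18-crown-6, THF, −78 °C
Reagents that add atoms: methyl bis(2,2,2-trifluoroethyl)phosphonoacetate, COC(=O)CP(=O)(OCC(F)(F)F)OCC(F)(F)F
Why: Still–Gennari olefination; fast irreversible elimination from the kinetic adduct should give the Z-enoate required for a cis-cyclopropane.

Step 4
Reactants: 4 methyl (2Z,4S)-5-[(tert-butyldimethylsilyl)oxy]-4-methylpent-2-enoate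
Product: 5 (2Z,4S)-5-[(tert-butyldimethylsilyl)oxy]-4-methylpent-2-en-1-ol
Conditions: iBu2AlH (2.5 equiv), CH2Cl2, −78 °C
Reagents that add atoms: none
Why: 1,2-Reduction of an enoate to the allylic alcohol with retention of the Z geometry.

Step 5
Reactants: 5 (2Z,4S)-5-[(tert-butyldimethylsilyl)oxy]-4-methylpent-2-en-1-ol
Product: 6 {(1S,2S)-2-[(2S)-1-[(tert-butyldimethylsilyl)oxy]propan-2-yl]cyclopropyl}methanol
Conditions: Et2Zn, CH2I2, DME, (4R,5R)-2-butyl-N,N,N',N'-tetramethyl-1,3,2-dioxaborolane-4,5-dicarboxamide (1.2 equiv), CH2Cl2, −10 → 25 °C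
Reagents that add atoms: diiodomethane, ICI
Why: Charette asymmetric Simmons–Smith cyclopropanation; stereospecific syn methylene transfer turns the Z-alkene into the cis ring, and the boron-bound allylic alkoxide directs the zinc carbenoid to one face, so both ring C stereocentres are set by the (4R,5R)-ligand, overriding the weak allylic-strain bias of the methyl centre.

Step 6
Reactants: 6 {(1S,2S)-2-[(2S)-1-[(tert-butyldimethylsilyl)oxy]propan-2-yl]cyclopropyl}methanol
Product: 7 (1S,2S)-2-[(2S)-1-[(tert-butyldimethylsilyl)oxy]propan-2-yl]cyclopropane-1-carbaldehyde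
Conditions: Dess–Martin periodinane, NaHCO3, CH2Cl2, 0 → 25 °C
Reagents that add atoms: none
Why: Buffered Dess–Martin oxidation; the cyclopropyl alpha-C–H is not readily enolised, so the cis relationship should be kept.

Step 7
Reactants: 7 (1S,2S)-2-[(2S)-1-[(tert-butyldimethylsilyl)oxy]propan-2-yl]cyclopropane-1-carbaldehyde
Product: 8 tert-butyl{(2S)-2-[(1R,2S)-2-(2,2-dibromoethenyl)cyclopropyl]propoxy}dimethylsilane
Conditions: CBr4, PPh3, 2,6-lutidine, CH2Cl2, 0 °C
Reagents that add atoms: carbon tetrabromide, BrC(Br)(Br)Br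
Why: First stage of the Corey–Fuchs homologation (Wittig reaction of the in situ dibromomethylene ylide) under neutral, buffered conditions.

Step 8
Reactants: 8 tert-butyl{(2S)-2-[(1R,2S)-2-(2,2-dibromoethenyl)cyclopropyl]propoxy}dimethylsilane
Product: 10 tert-butyldimethyl{(2S)-2-[(1R,2S)-2-[(trimethylsilyl)ethynyl]cyclopropyl]propoxy}silane, via lithium acetylide 9 (not isolated)
Conditions: n-BuLi (2.1 equiv), THF, −78 → 0 °C; then Me3SiCl, −78 → 25 °C
Reagents that add atoms: chlorotrimethylsilane, C[Si](C)(C)Cl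
Why: Second stage of the Corey–Fuchs reaction (Br/Li exchange, Fritsch–Buttenberg–Wiechell shift, deprotonation), with the acetylide capped as a C-silyl alkyne that masks the later bromoketone.

Step 9
Reactants: 10 tert-butyldimethyl{(2S)-2-[(1R,2S)-2-[(trimethylsilyl)ethynyl]cyclopropyl]propoxy}silane
Product: 11 (2S)-2-{(1R,2S)-2-[(trimethylsilyl)ethynyl]cyclopropyl}propan-1-ol
Conditions: camphorsulfonic acid (cat.), MeOH/CH2Cl2, 0 °C
Reagents that add atoms: none
Why: Acid-catalysed methanolysis removes the primary O-silyl group; the alkynyl C–Si bond is stable to acid and is cleaved only by base or fluoride.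

Step 10
Reactants: 11 (2S)-2-{(1R,2S)-2-[(trimethylsilyl)ethynyl]cyclopropyl}propan-1-ol
Product: 12 ({(1S,2R)-2-[(2S)-1-iodopropan-2-yl]cyclopropyl}ethynyl)trimethylsilane
Conditions: I2, PPh3, imidazole, CH2Cl2, 0 → 25 °C
Reagents that add atoms: iodine, II
Why: Appel-type iodination of a primary alcohol by SN2; no stereocentre is involved.

**Fragment E (side chain, side-chain-bearing ring carbon)**

Step 11
Reactants: 13 (R)-citronellic acid [(3R)-3,7-dimethyloct-6-enoic acid]; 14 (R)-4-benzyl-1,3-oxazolidin-2-one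
Product: 16 (4R)-4-benzyl-3-[(3R)-3,7-dimethyloct-6-enoyl]-1,3-oxazolidin-2-one, via mixed pivalic anhydride 15 (not isolated)
Conditions: pivaloyl chloride, Et3N, THF, −20 °C; then LiCl, 14, 25 °C
Reagents that add atoms: none
Why: N-Acylation of the Evans auxiliary through the mixed anhydride; attack occurs at the less hindered acyl group.

Step 12
Reactants: 16 (4R)-4-benzyl-3-[(3R)-3,7-dimethyloct-6-enoyl]-1,3-oxazolidin-2-one
Product: 17 tert-butyl (3R,4R)-3-{[(4R)-4-benzyl-2-oxo-1,3-oxazolidin-3-yl]carbonyl}-4,8-dimethylnon-7-enoate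
Conditions: NaN(SiMe3)2, THF, −78 °C; BrCH2CO2tBu, −78 → −40 °C
Reagents that add atoms: tert-butyl bromoacetate, CC(C)(C)OC(=O)CBr
Why: Evans alkylation; the chelated Z-sodium enolate is alkylated on the face opposite the benzyl group, which sets the side-chain-bearing ring carbon and installs ring A carbons C3 and C2 as CH2CO2tBu.

Step 13
Reactants: 17 tert-butyl (3R,4R)-3-{[(4R)-4-benzyl-2-oxo-1,3-oxazolidin-3-yl]carbonyl}-4,8-dimethylnon-7-enoate
Product: 18 tert-butyl (3R,4R)-3-[(ethylsulfanyl)carbonyl]-4,8-dimethylnon-7-enoate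
Conditions: EtSH, n-BuLi, THF, 0 °C
Reagents that add atoms: ethanethiol, CCS
Why: Thiolate cleavage of the imide at the exocyclic carbonyl (standard for hindered Evans imides); the non-basic thiolate should leave the alpha centre and the tert-butyl ester untouched.

**Union and elaboration**

Step 14
Reactants: 12 ({(1S,2R)-2-[(2S)-1-iodopropan-2-yl]cyclopropyl}ethynyl)trimethylsilane; 18 tert-butyl (3R,4R)-3-[(ethylsulfanyl)carbonyl]-4,8-dimethylnon-7-enoate
Product: 20 tert-butyl (3R,6R)-3-[(2R)-6-methylhept-5-en-2-yl]-4-oxo-6-{(1S,2S)-2-[(trimethylsilyl)ethynyl]cyclopropyl}heptanoate, via alkylzinc iodide 19 (not isolated)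
Conditions: Zn dust (activated with BrCH2CH2Br and Me3SiCl), THF, 40 °C; then 18, PdCl2(PPh3)2 (10 mol%), toluene, 25 °C
Reagents that add atoms: none
Why: Fukuyama coupling; the alkylzinc transmetalates to the acyl-palladium formed from the thioester and gives the ketone without over-addition, enolisation of the alpha centre or attack on the tert-butyl ester.

Step 15
Reactants: 20 tert-butyl (3R,6R)-3-[(2R)-6-methylhept-5-en-2-yl]-4-oxo-6-{(1S,2S)-2-[(trimethylsilyl)ethynyl]cyclopropyl}heptanoate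
Product: 21 tert-butyl (3R,4R,6R)-4-hydroxy-3-[(2R)-6-methylhept-5-en-2-yl]-6-{(1S,2S)-2-[(trimethylsilyl)ethynyl]cyclopropyl}heptanoate
Conditions: (S)-2-methyl-CBS-oxazaborolidine (0.3 equiv), catecholborane, toluene, −78 → −40 °C
Reagents that add atoms: none
Why: CBS reduction; the ketone binds with the doubly branched alpha-carbon as the large group and CH2 as the small one, so the (S)-catalyst should deliver hydride to give the (4R)-carbinol (the future acetoxy carbon) by reagent control, against the Felkin preference of the neighbouring centre.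

Step 16
Reactants: 21 tert-butyl (3R,4R,6R)-4-hydroxy-3-[(2R)-6-methylhept-5-en-2-yl]-6-{(1S,2S)-2-[(trimethylsilyl)ethynyl]cyclopropyl}heptanoate
Product: 22 tert-butyl (3R,4R,6R)-3-[(2R)-6-methylhept-5-en-2-yl]-4-[(triethylsilyl)oxy]-6-{(1S,2S)-2-[(trimethylsilyl)ethynyl]cyclopropyl}heptanoate
Conditions: Et3SiOTf, 2,6-lutidine, CH2Cl2, −78 °C
Reagents that add atoms: triethylsilyl trifluoromethanesulfonate, CC[Si](CC)(CC)OS(=O)(=O)C(F)(F)F
Why: Silylation of the hindered secondary alcohol blocks O-phosphinylation and gamma-lactonisation in the next step; an acetate could not be used here because it would be enolised.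

Step 17
Reactants: 22 tert-butyl (3R,4R,6R)-3-[(2R)-6-methylhept-5-en-2-yl]-4-[(triethylsilyl)oxy]-6-{(1S,2S)-2-[(trimethylsilyl)ethynyl]cyclopropyl}heptanoate
Product: 24 tert-butyl (3R,4R,6R)-2-(diethoxyphosphoryl)-3-[(2R)-6-methylhept-5-en-2-yl]-4-[(triethylsilyl)oxy]-6-{(1S,2S)-2-[(trimethylsilyl)ethynyl]cyclopropyl}heptanoate (C2 epimers), via diethyl phosphonite 23 (not isolated)
Conditions: LiN(iPr)2, THF, −78 °C; ClP(OEt)2, −78 → 0 °C; then 30% H2O2, 0 °C
Reagents that add atoms: diethyl chlorophosphite, CCOP(Cl)OCC; hydrogen peroxide, OO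
Why: C-Phosphinylation of the ester lithium enolate with a trivalent phosphorus chloride (C-selective, unlike the pentavalent chlorophosphate) followed by oxidation gives the phosphonoacetate; the ester CH2 is the only acidic site.

Step 18
Reactants: 24 tert-butyl (3R,4R,6R)-2-(diethoxyphosphoryl)-3-[(2R)-6-methylhept-5-en-2-yl]-4-[(triethylsilyl)oxy]-6-{(1S,2S)-2-[(trimethylsilyl)ethynyl]cyclopropyl}heptanoate
Product: 25 tert-butyl (3R,4R,6R)-2-(diethoxyphosphoryl)-4-hydroxy-3-[(2R)-6-methylhept-5-en-2-yl]-6-{(1S,2S)-2-[(trimethylsilyl)ethynyl]cyclopropyl}heptanoate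
Conditions: pyridinium p-toluenesulfonate, MeOH, 25 °C
Reagents that add atoms: none
Why: Mild acidic methanolysis of the triethylsilyl ether; the alkynylsilane and the tert-butyl ester are stable, and the bulky ester resists lactonisation.

Step 19
Reactants: 25 tert-butyl (3R,4R,6R)-2-(diethoxyphosphoryl)-4-hydroxy-3-[(2R)-6-methylhept-5-en-2-yl]-6-{(1S,2S)-2-[(trimethylsilyl)ethynyl]cyclopropyl}heptanoate
Product: 26 tert-butyl (3R,4R,6R)-4-(acetyloxy)-2-(diethoxyphosphoryl)-3-[(2R)-6-methylhept-5-en-2-yl]-6-{(1S,2S)-2-[(trimethylsilyl)ethynyl]cyclopropyl}heptanoate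
Conditions: Ac2O, DMAP (cat.), pyridine, 25 °C
Reagents that add atoms: acetic anhydride, CC(=O)OC(C)=O
Why: DMAP-catalysed acetylation installs the acetate of the target with retention; the phosphonoacetate C–H is not acylated without a Lewis acid.

Step 20
Reactants: 26 tert-butyl (3R,4R,6R)-4-(acetyloxy)-2-(diethoxyphosphoryl)-3-[(2R)-6-methylhept-5-en-2-yl]-6-{(1S,2S)-2-[(trimethylsilyl)ethynyl]cyclopropyl}heptanoate
Product: 27 tert-butyl (3R,4R,6R)-4-(acetyloxy)-6-[(1S,2S)-2-(bromoethynyl)cyclopropyl]-2-(diethoxyphosphoryl)-3-[(2R)-6-methylhept-5-en-2-yl]heptanoate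
Conditions: N-bromosuccinimide (1.1 equiv), AgNO3 (10 mol%), dry acetone, 25 °C, dark
Reagents that add atoms: N-bromosuccinimide, O=C1CCC(=O)N1Br
Why: Silver-catalysed desilylative bromination of an alkynylsilane through the silver acetylide; this is faster than reaction at the trisubstituted alkene when water and light are excluded, and it avoids a basic desilylation that would cleave the acetate.

Step 21
Reactants: 27 tert-butyl (3R,4R,6R)-4-(acetyloxy)-6-[(1S,2S)-2-(bromoethynyl)cyclopropyl]-2-(diethoxyphosphoryl)-3-[(2R)-6-methylhept-5-en-2-yl]heptanoate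
Product: 29 (3R,4R,6R)-4-(acetyloxy)-6-[(1S,2S)-2-(bromoethynyl)cyclopropyl]-2-(diethoxyphosphoryl)-3-[(2R)-6-methylhept-5-en-2-yl]heptanoic acid, via trimethylsilyl ester 28 (not isolated)
Conditions: Me3SiOTf, 2,6-lutidine, CH2Cl2, 0 °C; then pH 4 aqueous buffer
Reagents that add atoms: none
Why: Silyl-triflate cleavage of the tert-butyl ester (loss of 2-methylpropene, silyl ester hydrolysed on work-up) proceeds without protic acid, so the trisubstituted alkene and the acetate should survive.

Step 22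
Reactants: 29 (3R,4R,6R)-4-(acetyloxy)-6-[(1S,2S)-2-(bromoethynyl)cyclopropyl]-2-(diethoxyphosphoryl)-3-[(2R)-6-methylhept-5-en-2-yl]heptanoic acid
Product: 30 (3R,4R,6R)-4-(acetyloxy)-6-[(1S,2S)-2-(bromoacetyl)cyclopropyl]-2-(diethoxyphosphoryl)-3-[(2R)-6-methylhept-5-en-2-yl]heptanoic acid
Conditions: XPhosAuNTf2 (3 mol%), H2O (5 equiv), 1,2-dichloroethane, 40 °C
Reagents that add atoms: water, O
Why: Gold-catalysed hydration of a 1-bromoalkyne; water adds at the internal, cyclopropyl-stabilised carbon to give the bromomethyl ketone regioselectively, under neutral conditions that tolerate the acid, acetate and remote alkene.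

Step 23
Reactants: 30 (3R,4R,6R)-4-(acetyloxy)-6-[(1S,2S)-2-(bromoacetyl)cyclopropyl]-2-(diethoxyphosphoryl)-3-[(2R)-6-methylhept-5-en-2-yl]heptanoic acid
Product: 32 (+)-acetoxycrenulide, via keto phosphono macrolactone 31 (not isolated)
Conditions: Cs2CO3 (4 equiv), DMF, 40 °C, 30 added by syringe pump over 12 h (final 2 mM); then 60 °C, 3 h
Reagents that add atoms: none
Why: Cs2CO3 first turns the acid into its caesium carboxylate, which displaces the primary alpha-keto bromide intramolecularly (11-exo-tet SN2, the caesium-carboxylate macrolactonisation type) to give 31; the same base then deprotonates the phosphonoacetate carbon, which adds to the cyclopropyl ketone and expels diethyl phosphate (intramolecular Horner–Wadsworth–Emmons, the standard closure of alpha-(phosphonoacyloxy) ketones to butenolides). Ring A closes 5-exo-trig, and because its C3 and C4 are already joined by the six-carbon chain, the same C3=C4 bond contracts the eleven-membered lactone transannularly into the eight-membered ring B. No stereocentre is created: the olefin geometry is fixed by the five-membered ring and both phosphonate epimers converge. The six existing centres are untouched because the cyclopropyl ketone cannot enolise into the three-membered ring and the non-nucleophilic carbonate should spare the acetate. The step needs ring closure over intermolecular O-alkylation, and O- over C-alkylation; the first is secured by high dilution, the caesium effect and the U-turn imposed by the cis-cyclopropane, the second by the large pKa gap between the CO2H and the P–CH–C(=O) carbon. Once 31 exists, the olefination is a five-ring process and should outrun all intermolecular paths.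

**Compound list**
1 | methyl (R)-3-hydroxy-2-methylpropanoate | OC[C@@H](C)C(=O)OC | starting material
2 | methyl (R)-3-[(tert-butyldimethylsilyl)oxy]-2-methylpropanoate | CC(C)(C)[Si](C)(C)OC[C@@H](C)C(=O)OC | intermediate
3 | (R)-3-[(tert-butyldimethylsilyl)oxy]-2-methylpropanal | CC(C)(C)[Si](C)(C)OC[C@@H](C)C=O | intermediate
4 | methyl (2Z,4S)-5-[(tert-butyldimethylsilyl)oxy]-4-methylpent-2-enoate | CC(C)(C)[Si](C)(C)OC[C@@H](C)/C=C\C(=O)OC | intermediate
5 | (2Z,4S)-5-[(tert-butyldimethylsilyl)oxy]-4-methylpent-2-en-1-ol | CC(C)(C)[Si](C)(C)OC[C@@H](C)/C=C\CO | intermediate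
6 | {(1S,2S)-2-[(2S)-1-[(tert-butyldimethylsilyl)oxy]propan-2-yl]cyclopropyl}methanol | CC(C)(C)[Si](C)(C)OC[C@@H](C)[C@@H]1C[C@@H]1CO | intermediate
7 | (1S,2S)-2-[(2S)-1-[(tert-butyldimethylsilyl)oxy]propan-2-yl]cyclopropane-1-carbaldehyde | CC(C)(C)[Si](C)(C)OC[C@@H](C)[C@@H]1C[C@@H]1C=O | intermediate
8 | tert-butyl{(2S)-2-[(1R,2S)-2-(2,2-dibromoethenyl)cyclopropyl]propoxy}dimethylsilane | CC(C)(C)[Si](C)(C)OC[C@@H](C)[C@@H]1C[C@@H]1C=C(Br)Br | intermediate
9 | ({(1S,2R)-2-[(2S)-1-[(tert-butyldimethylsilyl)oxy]propan-2-yl]cyclopropyl}ethynyl)lithium | CC(C)(C)[Si](C)(C)OC[C@@H](C)[C@@H]1C[C@@H]1C#C[Li] | intermediate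
10 | tert-butyldimethyl{(2S)-2-[(1R,2S)-2-[(trimethylsilyl)ethynyl]cyclopropyl]propoxy}silane | CC(C)(C)[Si](C)(C)OC[C@@H](C)[C@@H]1C[C@@H]1C#C[Si](C)(C)C | intermediate
11 | (2S)-2-{(1R,2S)-2-[(trimethylsilyl)ethynyl]cyclopropyl}propan-1-ol | OC[C@@H](C)[C@@H]1C[C@@H]1C#C[Si](C)(C)C | intermediate
12 | ({(1S,2R)-2-[(2S)-1-iodopropan-2-yl]cyclopropyl}ethynyl)trimethylsilane | IC[C@@H](C)[C@@H]1C[C@@H]1C#C[Si](C)(C)C | intermediate
13 | (R)-citronellic acid, (3R)-3,7-dimethyloct-6-enoic acid | OC(=O)C[C@H](C)CCC=C(C)C | starting material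
14 | (R)-4-benzyl-1,3-oxazolidin-2-one | O=C1OC[C@@H](Cc2ccccc2)N1 | starting material
15 | (3R)-3,7-dimethyloct-6-enoic pivalic anhydride | CC(C)(C)C(=O)OC(=O)C[C@H](C)CCC=C(C)C | intermediate
16 | (4R)-4-benzyl-3-[(3R)-3,7-dimethyloct-6-enoyl]-1,3-oxazolidin-2-one | O=C1OC[C@@H](Cc2ccccc2)N1C(=O)C[C@H](C)CCC=C(C)C | intermediate
17 | tert-butyl (3R,4R)-3-{[(4R)-4-benzyl-2-oxo-1,3-oxazolidin-3-yl]carbonyl}-4,8-dimethylnon-7-enoate | O=C1OC[C@@H](Cc2ccccc2)N1C(=O)[C@H](CC(=O)OC(C)(C)C)[C@H](C)CCC=C(C)C | intermediate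
18 | tert-butyl (3R,4R)-3-[(ethylsulfanyl)carbonyl]-4,8-dimethylnon-7-enoate | CCSC(=O)[C@H](CC(=O)OC(C)(C)C)[C@H](C)CCC=C(C)C | intermediate
19 | iodo{(2S)-2-[(1R,2S)-2-[(trimethylsilyl)ethynyl]cyclopropyl]propyl}zinc | I[Zn]C[C@@H](C)[C@@H]1C[C@@H]1C#C[Si](C)(C)C | intermediate
20 | tert-butyl (3R,6R)-3-[(2R)-6-methylhept-5-en-2-yl]-4-oxo-6-{(1S,2S)-2-[(trimethylsilyl)ethynyl]cyclopropyl}heptanoate | CC(C)(C)OC(=O)C[C@H]([C@H](C)CCC=C(C)C)C(=O)C[C@@H](C)[C@@H]1C[C@@H]1C#C[Si](C)(C)C | intermediate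
21 | tert-butyl (3R,4R,6R)-4-hydroxy-3-[(2R)-6-methylhept-5-en-2-yl]-6-{(1S,2S)-2-[(trimethylsilyl)ethynyl]cyclopropyl}heptanoate | CC(C)(C)OC(=O)C[C@H]([C@H](C)CCC=C(C)C)[C@H](O)C[C@@H](C)[C@@H]1C[C@@H]1C#C[Si](C)(C)C | intermediate
22 | tert-butyl (3R,4R,6R)-3-[(2R)-6-methylhept-5-en-2-yl]-4-[(triethylsilyl)oxy]-6-{(1S,2S)-2-[(trimethylsilyl)ethynyl]cyclopropyl}heptanoate | CC(C)(C)OC(=O)C[C@H]([C@H](C)CCC=C(C)C)[C@H](O[Si](CC)(CC)CC)C[C@@H](C)[C@@H]1C[C@@H]1C#C[Si](C)(C)C | intermediate
23 | tert-butyl (3R,4R,6R)-2-(diethoxyphosphanyl)-3-[(2R)-6-methylhept-5-en-2-yl]-4-[(triethylsilyl)oxy]-6-{(1S,2S)-2-[(trimethylsilyl)ethynyl]cyclopropyl}heptanoate (C2 epimers) | CCOP(OCC)C(C(=O)OC(C)(C)C)[C@H]([C@H](C)CCC=C(C)C)[C@H](O[Si](CC)(CC)CC)C[C@@H](C)[C@@H]1C[C@@H]1C#C[Si](C)(C)C | intermediate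
24 | tert-butyl (3R,4R,6R)-2-(diethoxyphosphoryl)-3-[(2R)-6-methylhept-5-en-2-yl]-4-[(triethylsilyl)oxy]-6-{(1S,2S)-2-[(trimethylsilyl)ethynyl]cyclopropyl}heptanoate (C2 epimers) | CCOP(=O)(OCC)C(C(=O)OC(C)(C)C)[C@H]([C@H](C)CCC=C(C)C)[C@H](O[Si](CC)(CC)CC)C[C@@H](C)[C@@H]1C[C@@H]1C#C[Si](C)(C)C | intermediate
25 | tert-butyl (3R,4R,6R)-2-(diethoxyphosphoryl)-4-hydroxy-3-[(2R)-6-methylhept-5-en-2-yl]-6-{(1S,2S)-2-[(trimethylsilyl)ethynyl]cyclopropyl}heptanoate (C2 epimers) | CCOP(=O)(OCC)C(C(=O)OC(C)(C)C)[C@H]([C@H](C)CCC=C(C)C)[C@H](O)C[C@@H](C)[C@@H]1C[C@@H]1C#C[Si](C)(C)C | intermediate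
26 | tert-butyl (3R,4R,6R)-4-(acetyloxy)-2-(diethoxyphosphoryl)-3-[(2R)-6-methylhept-5-en-2-yl]-6-{(1S,2S)-2-[(trimethylsilyl)ethynyl]cyclopropyl}heptanoate (C2 epimers) | CCOP(=O)(OCC)C(C(=O)OC(C)(C)C)[C@H]([C@H](C)CCC=C(C)C)[C@H](OC(C)=O)C[C@@H](C)[C@@H]1C[C@@H]1C#C[Si](C)(C)C | intermediate
27 | tert-butyl (3R,4R,6R)-4-(acetyloxy)-6-[(1S,2S)-2-(bromoethynyl)cyclopropyl]-2-(diethoxyphosphoryl)-3-[(2R)-6-methylhept-5-en-2-yl]heptanoate (C2 epimers) | CCOP(=O)(OCC)C(C(=O)OC(C)(C)C)[C@H]([C@H](C)CCC=C(C)C)[C@H](OC(C)=O)C[C@@H](C)[C@@H]1C[C@@H]1C#CBr | intermediate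
28 | trimethylsilyl (3R,4R,6R)-4-(acetyloxy)-6-[(1S,2S)-2-(bromoethynyl)cyclopropyl]-2-(diethoxyphosphoryl)-3-[(2R)-6-methylhept-5-en-2-yl]heptanoate (C2 epimers) | CCOP(=O)(OCC)C(C(=O)O[Si](C)(C)C)[C@H]([C@H](C)CCC=C(C)C)[C@H](OC(C)=O)C[C@@H](C)[C@@H]1C[C@@H]1C#CBr | intermediate
29 | (3R,4R,6R)-4-(acetyloxy)-6-[(1S,2S)-2-(bromoethynyl)cyclopropyl]-2-(diethoxyphosphoryl)-3-[(2R)-6-methylhept-5-en-2-yl]heptanoic acid (C2 epimers) | CCOP(=O)(OCC)C(C(=O)O)[C@H]([C@H](C)CCC=C(C)C)[C@H](OC(C)=O)C[C@@H](C)[C@@H]1C[C@@H]1C#CBr | intermediate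
30 | (3R,4R,6R)-4-(acetyloxy)-6-[(1S,2S)-2-(bromoacetyl)cyclopropyl]-2-(diethoxyphosphoryl)-3-[(2R)-6-methylhept-5-en-2-yl]heptanoic acid (C2 epimers) | CCOP(=O)(OCC)C(C(=O)O)[C@H]([C@H](C)CCC=C(C)C)[C@H](OC(C)=O)C[C@@H](C)[C@@H]1C[C@@H]1C(=O)CBr | intermediate
31 | (1S,7R,8R,10R,11S)-6-(diethoxyphosphoryl)-10-methyl-7-[(2R)-6-methylhept-5-en-2-yl]-2,5-dioxo-4-oxabicyclo[9.1.0]dodecan-8-yl acetate (C6 epimers; 11-membered keto phosphono lactone) | CCOP(=O)(OCC)C1[C@H]([C@H](C)CCC=C(C)C)[C@H](OC(C)=O)C[C@@H](C)[C@@H]2C[C@@H]2C(=O)COC1=O | intermediate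
32 | (+)-acetoxycrenulide: butenolide ring A fused at C3=C4 to cyclooctene ring B with cis-fused cyclopropane ring C; acetoxy carbon R, side-chain-bearing ring carbon S, methyl carbon R, cyclopropane carbons S and S, side-chain carbon R | CC(=O)O[C@@H]1C[C@@H](C)[C@@H]2C[C@@H]2C2=C(C(=O)OC2)[C@@H]1[C@H](C)CCC=C(C)C | target

**Totals**
Total step count: 23. Longest linear sequence: 20 (steps 1–10, then 14–23).

**Steps most likely to fail**

1. Step 23 (key step). The risk is that bimolecular O-alkylation (dimer and oligomer formation) outruns closure of the strained eleven-membered ring, or that the bromoketone is consumed by base before the carboxylate captures it. The fallback separates the two events and closes the lactone by acyl activation instead of carboxylate alkylation. It sets out from 27: gold-catalysed hydration (XPhosAuNTf2, H2O) should give the bromoketone tert-butyl ester F1. Potassium formate in MeOH at 50 °C (displacement, then in situ methanolysis of the formate) should give the alpha-hydroxy ketone F2. Me3SiOTf/2,6-lutidine followed by aqueous work-up should give the hydroxy ketone seco-acid F3. Shiina macrolactonisation (2-methyl-6-nitrobenzoic anhydride, DMAP, CH2Cl2, slow addition, 1 mM), which has precedent for medium-ring lactones, then forms the C2(=O)–O1 bond and rejoins the route at 31, now isolated. LiCl/DBU in MeCN then carries 31 to 32 by the same transannular olefination.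

2. Step 15. The risk is eroded facial selectivity in hydride delivery, because catalyst control opposes the Felkin preference of the adjacent stereocentre (mismatched double stereodifferentiation). The fallback sets the carbinol in the C–C bond-forming event, where the Felkin–Anh preference is matched to the required configuration. It sets out from 18 and 12: Fukuyama reduction of 18 (Et3SiH, Pd/C, acetone) should give tert-butyl (3R,4R)-3-formyl-4,8-dimethylnon-7-enoate F4. Iodide 12 is converted by t-BuLi (2 equiv, Et2O, −78 °C) into the alkyllithium F5 (stereocentres unchanged), which adds to F4 at −78 °C anti to the branched side chain. This rejoins the route at 21 and bypasses steps 14 and 15.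

3. Step 14. The risk is slow acyl transfer at the doubly branched thioester, which would let protodezincation or beta-hydride elimination of the alkylzinc compete. The fallback forms the ketone by 1,2-addition instead of palladium catalysis. It sets out from 17: transamination with MeNH(OMe)·HCl/AlMe3 (CH2Cl2, 0 °C) should give the Weinreb amide tert-butyl (3R,4R)-3-[methoxy(methyl)carbamoyl]-4,8-dimethylnon-7-enoate F6. The alkyllithium F5 (from 12 and t-BuLi as above) adds at −78 °C through the stable chelated tetrahedral intermediate and rejoins the route at 20.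

**Further compounds**
F1 | step 23 | tert-butyl (3R,4R,6R)-4-(acetyloxy)-6-[(1S,2S)-2-(bromoacetyl)cyclopropyl]-2-(diethoxyphosphoryl)-3-[(2R)-6-methylhept-5-en-2-yl]heptanoate (C2 epimers) | CCOP(=O)(OCC)C(C(=O)OC(C)(C)C)[C@H]([C@H](C)CCC=C(C)C)[C@H](OC(C)=O)C[C@@H](C)[C@@H]1C[C@@H]1C(=O)CBr
F2 | step 23 | tert-butyl (3R,4R,6R)-4-(acetyloxy)-2-(diethoxyphosphoryl)-6-[(1S,2S)-2-(hydroxyacetyl)cyclopropyl]-3-[(2R)-6-methylhept-5-en-2-yl]heptanoate (C2 epimers) | CCOP(=O)(OCC)C(C(=O)OC(C)(C)C)[C@H]([C@H](C)CCC=C(C)C)[C@H](OC(C)=O)C[C@@H](C)[C@@H]1C[C@@H]1C(=O)CO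
F3 | step 23 | (3R,4R,6R)-4-(acetyloxy)-2-(diethoxyphosphoryl)-6-[(1S,2S)-2-(hydroxyacetyl)cyclopropyl]-3-[(2R)-6-methylhept-5-en-2-yl]heptanoic acid (C2 epimers) | CCOP(=O)(OCC)C(C(=O)O)[C@H]([C@H](C)CCC=C(C)C)[C@H](OC(C)=O)C[C@@H](C)[C@@H]1C[C@@H]1C(=O)CO
F4 | step 15 | tert-butyl (3R,4R)-3-formyl-4,8-dimethylnon-7-enoate | O=C[C@H](CC(=O)OC(C)(C)C)[C@H](C)CCC=C(C)C
F5 | step 15 | {2-[2-(trimethylsilylethynyl)cyclopropyl]propyl}lithium (from 12, stereocentres unchanged) | [Li]C[C@@H](C)[C@@H]1C[C@@H]1C#C[Si](C)(C)C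
F6 | step 14 | tert-butyl (3R,4R)-3-[methoxy(methyl)carbamoyl]-4,8-dimethylnon-7-enoate | CON(C)C(=O)[C@H](CC(=O)OC(C)(C)C)[C@H](C)CCC=C(C)C
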